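Slowness is what needs reckoning here, in a charge that opens fast. Z meets X and a trace of G in three flasks that differ in temperature, and E at the end is wanted.

| flask | Z | X | G | time | remark | temperature |
|---|---|---|---|---|---|---|
| south-west | 0.067 M | 6.70 mM | 6.7 µM | 8.0 min | at −10 °C until 2.5 min, from then on at 5 °C |  |
| east | 0.067 M | 6.70 mM | 6.7 µM | 8.0 min |  | 5 °C |
| north-east | 0.067 M | 6.70 mM | 6.7 µM | 8.0 min |  | −10 °C |

    G → D (k1 = 7.5 × 10⁻⁴ s⁻¹, Ea1 = 191 kJ mol⁻¹)
    Z + G → E + G, rate k2*[Z]^2.5*[G]/(1 + ([Z]/Kh2)^2.5) (Kh2 = 0.051 M, k2 = 1.2 × 10⁶ M⁻²·⁵ s⁻¹, Ea2 = 9.00 kJ mol⁻¹)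
    Z ⇌ Q (K3 = 0.42, k3 = 0.20 s⁻¹, Ea3 = 75.0 kJ mol⁻¹, ΔH3 = −23.0 kJ mol⁻¹)
    Z + X → Z.X (k4 = 3.0 M⁻¹ s⁻¹, Ea4 = 46.0 kJ mol⁻¹)
    E + G ⇌ J + G, rate k5*[G]*[E] forward; the back reaction follows from the equilibrium constant (K5 = 0.58, k5 = 1200 M⁻¹ s⁻¹, Ea5 = 42.0 kJ mol⁻¹, ΔH5 = 4.00 kJ mol⁻¹)
    (constants at 5 °C)

- at 5 °C the constants are as listed, elsewhere as the activation energies and enthalpies make them

- the best flask by amount of E, in percent of the Z charged; "all alike" if 1.5 percentage points covers them all (south-west / east / north-east / all alike)
- amount of E at the end, in percent of the Z charged, south-west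
- amount of E at the end, in percent of the Z charged, east
- amount of E at the end, in percent of the Z charged, north-east

At high Z the rate law of step 2 flattens to a ceiling, and at 5 °C that ceiling would clear the charge in 14.2 s. Yet 8.0 min, 33.8 such spans, will not finish it.

The reckoning here joins the two ends. Once Z lies well below Kh2, the bottom of the rate law fades and step 2 follows its bare high power of Z. Q stays beside Z in the ratio K3, so Z is the part 1/(1+K3) of what remains. For the fraction of the charge still Z or Q, that fraction to the power −3/2 then climbs in a straight line with time, with slope (3/2)·k2·G·cZ^(3/2)/(1+K3)^(5/2), where cZ is the Z charged.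

In north-east, step 2 is slower by the factor 1.2 and K3 is 0.740, so the climb reaches 20.1. The fast opening supplies a starting value near one, far less than the climb, so the end forgets the start. This gives 13.5% left as Z or Q in north-east: the tail fraction, the part of the charge that the power law has not reached by the end.

With G averaged over its first-order loss in step 1, east has a tail of 9.33%. South-west, adding its cold and warm stretches, has 9.98%.

Z.X is counted at the full X charge, 10.0% of the Z. The reckoning assumes that the rest has reached the equilibrium split between E and J, with K5 at 0.580 warm and 0.526 cold. On that assumption E comes to 50.6% in south-west, 51.1% in east and 50.1% in north-east. That span of 1.00 percentage point sits inside the margin, so the reckoning says all alike.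

The forecast says all alike too, with 51.1%, 51.3% and 51.5%, holding that “its loss of rate in the tail is offset by a slightly more E-favourable equilibrium”. It differs from the reckoning in ranking north-east highest rather than lowest.

The simulation gives all alike: south-west 51.2%, east 51.4%, north-east 52.1%. Z and Q together read 13.1% in north-east, beside the tail fraction of 13.5%. The assumed split does not hold in north-east at the end: J over E reads 0.478, lower than the cold K5 of 0.526, and E is still made 1.26 times faster than it is used up, so the reckoned 50.1% stands below the flask. The back run from J to E is the main reason E reads 51.4% in east: with that run taken away, E in east falls to 6.58%. In the neighbour flask, north-east with 1.1 × 10⁻⁵ M of G, the tail fraction scales to 9.71%, giving E of 52.6%. That run gives Z and Q of 9.28% and E of 53.6%.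

The numbers of this flask are invented; what happens was integrated by code.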